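**Retrosynthetic overview**
- Both angelate esters are installed late (C15 first, C7 last); the C1 enone comes from a C1 carbinol by oxidation and exo-to-endo alkene isomerisation.
- The seven-membered ring is closed last (C5–C6) by an intramolecular ester-enolate aldol addition onto a bicyclo[3.1.1]heptan-6-one; the resulting tertiary C5–OH is then removed by radical deoxygenation.
- The cyclobutane and the six-membered ring are formed together by an intramolecular vinylketene–alkene [2+2] cycloaddition of an acyclic (2E,6E)-dienoic acid, directed by the C1 silyloxy stereocentre.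
- The acyclic acid comes from a catalytic asymmetric vinylogous Mukaiyama aldol (sets C1) on an enal built from geranyl acetate; C7 is set first, by ketoreductase reduction of an achiral β-keto ester.
- Ring order: four- and six-membered rings in one step, then the seven-membered ring.

**Assumption and labels:** the SMILES is read as the (4R,5S,6S,7R,10R,11R) enantiomer. Cyclic intermediates are named on the longipinane skeleton: C1(=O)–C2=C3(C12H3)–C4; cyclobutane C4–C5–C11–C10 (C11 bonded to C1, C10 bears C13H3); bridge C5–C6(C14H3)(C15H2O)–C7(O)–C8–C9–C10. The stereochemical outcomes of steps 12 and 13 are predictions from conformational models, not established results.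

**Step 1**
Reactants: 1 geranyl acetate
Product: 2 (2E)-3-methyl-6-oxohex-2-en-1-yl acetate
Conditions: O3 (1.0 equiv, Sudan Red 7B end-point), pyridine (3 equiv), CH2Cl2, −78 °C
Reagents that add atoms: ozone, [O-][O+]=O
Why: Chemoselective (pyridine-mediated reductive) ozonolysis cleaves the electron-rich distal trisubstituted alkene, the 2,3-alkene being deactivated by the allylic acetate; no stereocentre is formed.

**Step 2**
Reactants: 2 acetoxy aldehyde; 3 tert-butyl diazoacetate
Product: 4 tert-butyl (6E)-8-acetoxy-6-methyl-3-oxooct-6-enoate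
Conditions: SnCl2 (10 mol%), CH2Cl2, rt
Reagents that add atoms: none
Why: Roskamp homologation (Lewis-acid-catalysed diazo ester addition to the aldehyde, 1,2-hydride shift, loss of N2) gives the achiral β-keto ester directly.

**Step 3**
Reactants: 4 β-keto ester
Product: 5 tert-butyl (3R,6E)-8-acetoxy-3-hydroxy-6-methyloct-6-enoate
Conditions: ketoreductase (R-selective KRED), NADP+ (cat.), i-PrOH (10% v/v), phosphate buffer pH 7.0, 30 °C
Reagents that add atoms: none
Why: Enzymatic asymmetric ketone reduction by a ketoreductase (NADPH-dependent oxidoreductase) on a β-keto ester, with isopropanol recycling the cofactor; face-selective hydride delivery sets the first stereocentre (C3 here, C7 of the target, R).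

**Step 4**
Reactants: 5 acetoxy hydroxy ester
Product: 6 tert-butyl (3R,6E)-3,8-dihydroxy-6-methyloct-6-enoate
Conditions: K2CO3 (0.2 equiv), MeOH, 0 °C → rt
Reagents that add atoms: none
Why: Base-catalysed transesterification removes the primary allylic acetate while the tert-butyl ester and the carbinol centre are untouched.

**Step 5**
Reactants: 6 diol ester
Product: 7 tert-butyl (2R,3R,6E)-3,8-dihydroxy-2,6-dimethyloct-6-enoate
Conditions: LiN(i-Pr)2 (3.3 equiv), THF, −78 → −20 °C; MeI, DMPU, −78 → −10 °C; aq. NH4Cl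
Reagents that add atoms: iodomethane, CI
Why: Fráter–Seebach alkylation: the chelated alkoxide–enolate is methylated anti to the C3 chain (2R); this centre is re-enolised in step 13, so its purity is not critical.

**Step 6**
Reactants: 7 methylated diol ester
Product: 8 tert-butyl (2R,3R,6E)-3-hydroxy-2,6-dimethyl-8-oxooct-6-enoate
Conditions: MnO2 (15 equiv), CH2Cl2, rt
Reagents that add atoms: none
Why: MnO2 oxidises only the allylic primary alcohol, giving the (E)-enal and leaving the secondary β-hydroxy ester alone.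

**Step 7**
Reactants: 8 hydroxy enal
Product: 9 tert-butyl (2R,3R,6E)-3-[(tert-butyldimethylsilyl)oxy]-2,6-dimethyl-8-oxooct-6-enoate
Conditions: TBSOTf, 2,6-lutidine, CH2Cl2, −78 °C
Reagents that add atoms: tert-butyldimethylsilyl triflate, CC(C)(C)[Si](C)(C)OS(=O)(=O)C(F)(F)F
Why: Low-temperature O-silylation gives the bulky, non-chelating silyl ether that survives the sequence and is needed for the stereocontrol argued in step 13.

**Step 8**
Reactants: 10 methyl 3-methylbut-2-enoate
Product: 11 (1Z)-1-methoxy-3-methyl-1-[(tert-butyldimethylsilyl)oxy]buta-1,3-diene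
Conditions: LiN(i-Pr)2, THF, −78 °C; TBSCl, DMPU, −78 °C → rt; distillation
Reagents that add atoms: tert-butyldimethylsilyl chloride, CC(C)(C)[Si](C)(C)Cl
Why: γ-Deprotonation of the enoate and O-silylation give the silyl dienolate (ketene-acetal geometry is immaterial for the next step).

**Step 9**
Reactants: 9 silyloxy enal; 11 silyl dienolate
Product: 12 12-tert-butyl 1-methyl (2E,5S,6E,10R,11R)-10-[(tert-butyldimethylsilyl)oxy]-5-hydroxy-3,7,11-trimethyldodeca-2,6-dienedioate
Conditions: SiCl4 (1.1 equiv), chiral binaphthyl-2,2′-diamine-derived pentane-1,5-diyl-linked bisphosphoramide (5 mol%, the enantiomer directing Si-face attack), i-Pr2NEt (10 mol%), CH2Cl2, −78 °C; aq. NaHCO3/KF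
Reagents that add atoms: none
Why: Lewis-base-catalysed enantioselective vinylogous Mukaiyama aldol: γ-attack of the dienolate on the Si face of the enal sets the 5S carbinol (C1 of the skeleton) and gives the (2E)-3-methyl enoate with methyl cis to the ester.

**Step 10**
Reactants: 12 hydroxy diester
Product: 13 12-tert-butyl 1-methyl (2E,5S,6E,10R,11R)-10-[(tert-butyldimethylsilyl)oxy]-3,7,11-trimethyl-5-[(triethylsilyl)oxy]dodeca-2,6-dienedioate
Conditions: TESCl, imidazole, DMAP (cat.), CH2Cl2, 0 °C → rt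
Reagents that add atoms: chlorotriethylsilane, CC[Si](Cl)(CC)CC
Why: Mild silylation protects the allylic carbinol under non-ionising conditions as an ether that can later be removed in the presence of the TBS ether.

**Step 11**
Reactants: 13 bis-silyl diester
Product: 14 (2E,5S,6E,10R,11R)-12-tert-butoxy-10-[(tert-butyldimethylsilyl)oxy]-3,7,11-trimethyl-12-oxo-5-[(triethylsilyl)oxy]dodeca-2,6-dienoic acid
Conditions: LiOH·H2O, THF/MeOH/H2O, 40 °C; 0.5 M HCl to pH 4, 0 °C
Reagents that add atoms: lithium hydroxide, [Li+].[OH-]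
Why: Saponification cleaves the methyl ester only, the tert-butyl ester being inert to hydroxide.

**Step 12**
Reactants: 14 dienoic acid
Product: 17 tert-butyl (2R,3R)-3-[(tert-butyldimethylsilyl)oxy]-2-methyl-5-[(1R,2S,5R,7R)-7-methyl-4-methylidene-6-oxo-2-[(triethylsilyl)oxy]bicyclo[3.1.1]heptan-7-yl]pentanoate, via acid chloride 15 (not isolated), via vinylketene 16 (not isolated)
Conditions: 1-chloro-N,N,2-trimethylprop-1-en-1-amine, CH2Cl2, 0 °C → rt; then slow addition to Et3N (5 equiv), toluene, 110 °C, 0.005 M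
Reagents that add atoms: none
Why: Dehydrochlorination at the methyl cis to the acyl group gives a vinylketene that undergoes intramolecular ketene–alkene [2+2] cycloaddition; suprafacial addition to the (E)-alkene puts C13 syn to the three-carbon bridge and the side chain anti, and A(1,3) strain holds the C1–H in the alkene plane so the ketene adds anti to the silyloxy group, fixing C4, C10 and C11.

**Step 13**
Reactants: 17 bicyclic keto ester
Product: 18 tert-butyl (1S,4R,5R,6S,7R,10R,11R)-7-[(tert-butyldimethylsilyl)oxy]-5-hydroxy-1-[(triethylsilyl)oxy]longipin-3(12)-en-15-oate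
Conditions: LiN(i-Pr)2 (1.3 equiv), THF, −78 °C; AcOH, −78 °C
Reagents that add atoms: none
Why: Intramolecular ester-enolate aldol addition to the strained, non-enolisable cyclobutanone closes the seven-membered ring from the only face the tether reaches (fixing C5); A(1,3) strain keeps H7 in the enolate plane and attack must be syn to C8, so the ester carbon ends trans and the methyl cis to the C7 silyloxy group (6S).

**Step 14**
Reactants: 18 tricyclic hydroxy ester
Product: 19 (1S,4R,5R,6S,7R,10R,11R)-7-[(tert-butyldimethylsilyl)oxy]-1-[(triethylsilyl)oxy]longipin-3(12)-ene-5,15-diol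
Conditions: LiAlH4, THF, 0 → 60 °C
Reagents that add atoms: none
Why: Hydride reduction of the hindered tert-butyl ester, assisted by the neighbouring aluminium alkoxide, gives the primary C15 alcohol without touching any stereocentre.

**Step 15**
Reactants: 19 1,3-diol
Product: 20 (1S,4R,5R,6S,7R,10R,11R)-7-[(tert-butyldimethylsilyl)oxy]-1-[(triethylsilyl)oxy]longipin-3(12)-ene-5,15-diyl thiocarbonate (six-membered cyclic thionocarbonate)
Conditions: 1,1′-thiocarbonyldiimidazole, DMAP (cat.), toluene, 110 °C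
Reagents that add atoms: 1,1′-thiocarbonyldiimidazole, S=C(n1ccnc1)n1ccnc1
Why: Thioacylation of the primary alcohol followed by intramolecular six-membered ring closure derivatises the very hindered tertiary C5–OH, which cannot eliminate because every β-hydrogen is at a bridgehead.

**Step 16**
Reactants: 20 cyclic thionocarbonate
Product: 22 (1S,4R,5S,6S,7R,10R,11R)-7-[(tert-butyldimethylsilyl)oxy]-1-[(triethylsilyl)oxy]longipin-3(12)-en-15-ol, via stannyl thiolcarbonate 21 (not isolated)
Conditions: Bu3SnH, AIBN (cat.), toluene, 110 °C; then K2CO3, MeOH/H2O, rt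
Reagents that add atoms: none
Why: Barton–McCombie-type radical deoxygenation: stannyl radical adds to C=S, β-scission gives the more stable tertiary C5 radical, and hydrogen transfer from Bu3SnH on the only open face gives the cage-enforced 5S C–H; work-up hydrolysis frees O15.

**Step 17**
Reactants: 22 primary alcohol; 23 angelic acid
Product: 24 (1S,4R,5S,6S,7R,10R,11R)-7-[(tert-butyldimethylsilyl)oxy]-1-[(triethylsilyl)oxy]longipin-3(12)-en-15-yl (2Z)-2-methylbut-2-enoate
Conditions: 23, 2,4,6-trichlorobenzoyl chloride, Et3N, toluene, rt; then 22, 80 °C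
Reagents that add atoms: none
Why: Yamaguchi-type mixed-anhydride acylation without a nucleophilic catalyst esterifies the primary alcohol while avoiding Z-to-E isomerisation to the tiglate.

**Step 18**
Reactants: 24 bis-silyl angelate
Product: 25 (1S,4R,5S,6S,7R,10R,11R)-7-[(tert-butyldimethylsilyl)oxy]-1-hydroxylongipin-3(12)-en-15-yl (2Z)-2-methylbut-2-enoate
Conditions: PPTS (0.2 equiv), MeOH/CH2Cl2, 0 °C → rt
Reagents that add atoms: none
Why: Mild acid-catalysed methanolysis removes the triethylsilyl ether selectively; the hindered neopentyl TBS ether and the angelate are stable.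

**Step 19**
Reactants: 25 C1 alcohol
Product: 27 (4R,5S,6S,7R,10R,11R)-7-[(tert-butyldimethylsilyl)oxy]-1-oxolongipin-2-en-15-yl (2Z)-2-methylbut-2-enoate, via methylidene ketone 26 (not isolated)
Conditions: Dess–Martin periodinane, CH2Cl2, 0 °C → rt; basic alumina pad; then DBU (0.2 equiv), CH2Cl2, rt
Reagents that add atoms: none
Why: Dess–Martin oxidation gives the β,γ-unsaturated ketone, whose doubly activated C2 protons allow base-catalysed isomerisation of the exocyclic alkene into conjugation (verbenone-type enone); the C1 stereocentre is deliberately destroyed.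

**Step 20**
Reactants: 27 silyloxy enone
Product: 28 (4R,5S,6S,7R,10R,11R)-7-hydroxy-1-oxolongipin-2-en-15-yl (2Z)-2-methylbut-2-enoate
Conditions: HF·pyridine, THF, 0 → 40 °C
Reagents that add atoms: none
Why: Fluoride-mediated desilylation under mildly acidic conditions frees the C7 alcohol without acyl migration or angelate isomerisation.

**Step 21**
Reactants: 28 hydroxy enone angelate; 23 angelic acid
Product: 29 (4R,5S,6S,7R,10R,11R)-1-oxolongipin-2-ene-7,15-diyl bis[(2Z)-2-methylbut-2-enoate] (CNP0240716.2)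
Conditions: 23, 2,4,6-trichlorobenzoyl chloride, Et3N, toluene, rt; then 28, 100 °C
Reagents that add atoms: none
Why: The same mixed-anhydride (Yamaguchi-type) acylation at higher temperature esterifies the hindered neopentyl C7 alcohol; a 1,3-acyl shift would be harmless because both oxygens end as angelates.

**Compound list**
1 | geranyl acetate, (2E)-3,7-dimethylocta-2,6-dien-1-yl acetate | CC(C)=CCC/C(C)=C/COC(C)=O | starting material
2 | (2E)-3-methyl-6-oxohex-2-en-1-yl acetate | O=CCC/C(C)=C/COC(C)=O | intermediate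
3 | tert-butyl diazoacetate | CC(C)(C)OC(=O)C=[N+]=[N-] | starting material
4 | tert-butyl (6E)-8-acetoxy-6-methyl-3-oxooct-6-enoate | CC(C)(C)OC(=O)CC(=O)CC/C(C)=C/COC(C)=O | intermediate
5 | tert-butyl (3R,6E)-8-acetoxy-3-hydroxy-6-methyloct-6-enoate | CC(C)(C)OC(=O)C[C@H](O)CC/C(C)=C/COC(C)=O | intermediate
6 | tert-butyl (3R,6E)-3,8-dihydroxy-6-methyloct-6-enoate | CC(C)(C)OC(=O)C[C@H](O)CC/C(C)=C/CO | intermediate
7 | tert-butyl (2R,3R,6E)-3,8-dihydroxy-2,6-dimethyloct-6-enoate | CC(C)(C)OC(=O)[C@H](C)[C@H](O)CC/C(C)=C/CO | intermediate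
8 | tert-butyl (2R,3R,6E)-3-hydroxy-2,6-dimethyl-8-oxooct-6-enoate | CC(C)(C)OC(=O)[C@H](C)[C@H](O)CC/C(C)=C/C=O | intermediate
9 | tert-butyl (2R,3R,6E)-3-[(tert-butyldimethylsilyl)oxy]-2,6-dimethyl-8-oxooct-6-enoate | CC(C)(C)OC(=O)[C@H](C)[C@H](O[Si](C)(C)C(C)(C)C)CC/C(C)=C/C=O | intermediate
10 | methyl 3-methylbut-2-enoate | COC(=O)C=C(C)C | starting material
11 | (1Z)-1-methoxy-3-methyl-1-[(tert-butyldimethylsilyl)oxy]buta-1,3-diene | CO/C(O[Si](C)(C)C(C)(C)C)=C/C(C)=C | intermediate
12 | 12-tert-butyl 1-methyl (2E,5S,6E,10R,11R)-10-[(tert-butyldimethylsilyl)oxy]-5-hydroxy-3,7,11-trimethyldodeca-2,6-dienedioate | COC(=O)/C=C(\C)C[C@H](O)/C=C(\C)CC[C@@H](O[Si](C)(C)C(C)(C)C)[C@@H](C)C(=O)OC(C)(C)C | intermediate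
13 | 12-tert-butyl 1-methyl (2E,5S,6E,10R,11R)-10-[(tert-butyldimethylsilyl)oxy]-3,7,11-trimethyl-5-[(triethylsilyl)oxy]dodeca-2,6-dienedioate | COC(=O)/C=C(\C)C[C@H](O[Si](CC)(CC)CC)/C=C(\C)CC[C@@H](O[Si](C)(C)C(C)(C)C)[C@@H](C)C(=O)OC(C)(C)C | intermediate
14 | (2E,5S,6E,10R,11R)-12-tert-butoxy-10-[(tert-butyldimethylsilyl)oxy]-3,7,11-trimethyl-12-oxo-5-[(triethylsilyl)oxy]dodeca-2,6-dienoic acid | OC(=O)/C=C(\C)C[C@H](O[Si](CC)(CC)CC)/C=C(\C)CC[C@@H](O[Si](C)(C)C(C)(C)C)[C@@H](C)C(=O)OC(C)(C)C | intermediate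
15 | acid chloride of 14, tert-butyl (2R,3R,6E,8S,10E)-3-[(tert-butyldimethylsilyl)oxy]-12-chloro-2,6,10-trimethyl-12-oxo-8-[(triethylsilyl)oxy]dodeca-6,10-dienoate | ClC(=O)/C=C(\C)C[C@H](O[Si](CC)(CC)CC)/C=C(\C)CC[C@@H](O[Si](C)(C)C(C)(C)C)[C@@H](C)C(=O)OC(C)(C)C | intermediate
16 | vinylketene, tert-butyl (2R,3R,6E,8S)-3-[(tert-butyldimethylsilyl)oxy]-2,6-dimethyl-10-methylidene-12-oxo-8-[(triethylsilyl)oxy]dodeca-6,11-dienoate | O=C=CC(=C)C[C@H](O[Si](CC)(CC)CC)/C=C(\C)CC[C@@H](O[Si](C)(C)C(C)(C)C)[C@@H](C)C(=O)OC(C)(C)C | intermediate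
17 | tert-butyl (2R,3R)-3-[(tert-butyldimethylsilyl)oxy]-2-methyl-5-[(1R,2S,5R,7R)-7-methyl-4-methylidene-6-oxo-2-[(triethylsilyl)oxy]bicyclo[3.1.1]heptan-7-yl]pentanoate (7-methyl syn to the C2–C4 bridge, silyloxy anti to C7) | O=C1[C@H]2[C@@H](O[Si](CC)(CC)CC)CC(=C)[C@@H]1[C@@]2(C)CC[C@@H](O[Si](C)(C)C(C)(C)C)[C@@H](C)C(=O)OC(C)(C)C | intermediate
18 | tert-butyl (1S,4R,5R,6S,7R,10R,11R)-7-[(tert-butyldimethylsilyl)oxy]-5-hydroxy-1-[(triethylsilyl)oxy]longipin-3(12)-en-15-oate | CC(C)(C)OC(=O)[C@]1(C)[C@]2(O)[C@H]3[C@@H](O[Si](CC)(CC)CC)CC(=C)[C@@H]2[C@@]3(C)CC[C@H]1O[Si](C)(C)C(C)(C)C | intermediate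
19 | (1S,4R,5R,6S,7R,10R,11R)-7-[(tert-butyldimethylsilyl)oxy]-1-[(triethylsilyl)oxy]longipin-3(12)-ene-5,15-diol | OC[C@]1(C)[C@]2(O)[C@H]3[C@@H](O[Si](CC)(CC)CC)CC(=C)[C@@H]2[C@@]3(C)CC[C@H]1O[Si](C)(C)C(C)(C)C | intermediate
20 | 5,15-cyclic thionocarbonate of 19, (1S,4R,5R,6S,7R,10R,11R) | S=C4OC[C@]1(C)[C@]2(O4)[C@H]3[C@@H](O[Si](CC)(CC)CC)CC(=C)[C@@H]2[C@@]3(C)CC[C@H]1O[Si](C)(C)C(C)(C)C | intermediate
21 | O-[(1S,4R,5S,6S,7R,10R,11R)-7-[(tert-butyldimethylsilyl)oxy]-1-[(triethylsilyl)oxy]longipin-3(12)-en-15-yl] S-(tributylstannyl) thiocarbonate | CCCC[Sn](CCCC)(CCCC)SC(=O)OC[C@]1(C)[C@@H]2[C@H]3[C@@H](O[Si](CC)(CC)CC)CC(=C)[C@@H]2[C@@]3(C)CC[C@H]1O[Si](C)(C)C(C)(C)C | intermediate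
22 | (1S,4R,5S,6S,7R,10R,11R)-7-[(tert-butyldimethylsilyl)oxy]-1-[(triethylsilyl)oxy]longipin-3(12)-en-15-ol | OC[C@]1(C)[C@@H]2[C@H]3[C@@H](O[Si](CC)(CC)CC)CC(=C)[C@@H]2[C@@]3(C)CC[C@H]1O[Si](C)(C)C(C)(C)C | intermediate
23 | angelic acid, (2Z)-2-methylbut-2-enoic acid | C/C=C(/C)C(=O)O | starting material
24 | (1S,4R,5S,6S,7R,10R,11R)-7-[(tert-butyldimethylsilyl)oxy]-1-[(triethylsilyl)oxy]longipin-3(12)-en-15-yl (2Z)-2-methylbut-2-enoate | C/C=C(/C)C(=O)OC[C@]1(C)[C@@H]2[C@H]3[C@@H](O[Si](CC)(CC)CC)CC(=C)[C@@H]2[C@@]3(C)CC[C@H]1O[Si](C)(C)C(C)(C)C | intermediate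
25 | (1S,4R,5S,6S,7R,10R,11R)-7-[(tert-butyldimethylsilyl)oxy]-1-hydroxylongipin-3(12)-en-15-yl (2Z)-2-methylbut-2-enoate | C/C=C(/C)C(=O)OC[C@]1(C)[C@@H]2[C@H]3[C@@H](O)CC(=C)[C@@H]2[C@@]3(C)CC[C@H]1O[Si](C)(C)C(C)(C)C | intermediate
26 | (4R,5S,6S,7R,10R,11R)-7-[(tert-butyldimethylsilyl)oxy]-1-oxolongipin-3(12)-en-15-yl (2Z)-2-methylbut-2-enoate | C/C=C(/C)C(=O)OC[C@]1(C)[C@@H]2[C@H]3C(=O)CC(=C)[C@@H]2[C@@]3(C)CC[C@H]1O[Si](C)(C)C(C)(C)C | intermediate
27 | (4R,5S,6S,7R,10R,11R)-7-[(tert-butyldimethylsilyl)oxy]-1-oxolongipin-2-en-15-yl (2Z)-2-methylbut-2-enoate | C/C=C(/C)C(=O)OC[C@]1(C)[C@@H]2[C@H]3C(=O)C=C(C)[C@@H]2[C@@]3(C)CC[C@H]1O[Si](C)(C)C(C)(C)C | intermediate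
28 | (4R,5S,6S,7R,10R,11R)-7-hydroxy-1-oxolongipin-2-en-15-yl (2Z)-2-methylbut-2-enoate | C/C=C(/C)C(=O)OC[C@]1(C)[C@@H]2[C@H]3C(=O)C=C(C)[C@@H]2[C@@]3(C)CC[C@H]1O | intermediate
29 | (4R,5S,6S,7R,10R,11R)-1-oxolongipin-2-ene-7,15-diyl bis[(2Z)-2-methylbut-2-enoate], CNP0240716.2 | C/C=C(/C)C(=O)OC[C@]1(C)[C@@H]2[C@H]3C(=O)C=C(C)[C@@H]2[C@@]3(C)CC[C@H]1OC(=O)/C(C)=C\C | target

**Step count**
Total: 21 steps. Longest linear sequence: 20 steps (steps 1–7 and 9–21 from geranyl acetate); step 8 is a one-step side branch.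

**Three steps most likely to fail**

Step 12 (vinylketene [2+2]). The allylic silyloxy group lowers the nucleophilicity of the reacting alkene, and the ketene may oligomerise instead. The fallback sets out from acid 14. Coupling with pyrrolidine (EDC·HCl, HOBt, CH2Cl2) gives the pyrrolidine amide F1. Tf2O and 2,4,6-collidine in 1,2-dichloroethane (0 → 80 °C) then generate a vinylketeniminium ion, which is more electrophilic and does not dimerise. It should undergo the same crossed intramolecular [2+2] cycloaddition to the cyclobutaniminium triflate F2, and aqueous NaHCO3 hydrolysis returns to ketone 17. If instead the facial sense of the cycloaddition is opposite to the model, the antipodal catalyst in step 9 corrects it.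

Step 13 (aldol ring closure). Risks are retro-aldol, β-elimination of the silanolate from the lithium enolate, and formation of the C6 epimer. The fallback sets out from 17. Adding it to premixed LiN(i-Pr)2/Me3SiCl in THF at −100 °C traps the ester enolate as the tert-butyl trimethylsilyl ketene acetal F3 (E/Z mixture). TiCl4 in CH2Cl2 at −78 °C then effects an intramolecular Mukaiyama aldol through an open transition state with no basic enolate present. The same A(1,3) bias applies, and aqueous work-up returns to 18.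

Step 16 (deoxygenation at C5). The cyclic thionocarbonate may not close onto the hindered tertiary hydroxyl, or may fragment unselectively. The fallback sets out from diol 19. Ac2O/pyridine at 0 °C caps only the primary alcohol, giving the primary acetate F4. Methyl chlorooxoacetate with DMAP in pyridine/CH2Cl2 converts the tertiary alcohol to the tertiary methyl oxalate F5. Bu3SnH/AIBN in toluene at 110 °C (oxalate variant of radical deoxygenation) gives the deoxygenated acetate F6, and K2CO3 in MeOH returns to alcohol 22.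

**Further compounds**
F1 | step 12 | 1-[(2E,5S,6E,10R,11R)-12-tert-butoxy-10-[(tert-butyldimethylsilyl)oxy]-3,7,11-trimethyl-12-oxo-5-[(triethylsilyl)oxy]dodeca-2,6-dienoyl]pyrrolidine | O=C(/C=C(\C)C[C@H](O[Si](CC)(CC)CC)/C=C(\C)CC[C@@H](O[Si](C)(C)C(C)(C)C)[C@@H](C)C(=O)OC(C)(C)C)N1CCCC1
F2 | step 12 | pyrrolidin-1-ium-1-ylidene analogue of ketone 17 (C6=O of the bicycle replaced by C=N+(CH2)4), triflate salt | C1CC[N+](C1)=C2[C@H]3[C@@H](O[Si](CC)(CC)CC)CC(=C)[C@@H]2[C@@]3(C)CC[C@@H](O[Si](C)(C)C(C)(C)C)[C@@H](C)C(=O)OC(C)(C)C.[O-]S(=O)(=O)C(F)(F)F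
F3 | step 13 | tert-butyl trimethylsilyl ketene acetal of ester 17 (E/Z mixture at the ketene acetal, other centres as in 17) | O=C1[C@H]2[C@@H](O[Si](CC)(CC)CC)CC(=C)[C@@H]1[C@@]2(C)CC[C@@H](O[Si](C)(C)C(C)(C)C)C(C)=C(O[Si](C)(C)C)OC(C)(C)C
F4 | step 16 | (1S,4R,5R,6S,7R,10R,11R)-7-[(tert-butyldimethylsilyl)oxy]-5-hydroxy-1-[(triethylsilyl)oxy]longipin-3(12)-en-15-yl acetate | CC(=O)OC[C@]1(C)[C@]2(O)[C@H]3[C@@H](O[Si](CC)(CC)CC)CC(=C)[C@@H]2[C@@]3(C)CC[C@H]1O[Si](C)(C)C(C)(C)C
F5 | step 16 | 15-acetoxy-7-[(tert-butyldimethylsilyl)oxy]-1-[(triethylsilyl)oxy]longipin-3(12)-en-5-yl methyl oxalate (configuration as in F4) | CC(=O)OC[C@]1(C)[C@]2(OC(=O)C(=O)OC)[C@H]3[C@@H](O[Si](CC)(CC)CC)CC(=C)[C@@H]2[C@@]3(C)CC[C@H]1O[Si](C)(C)C(C)(C)C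
F6 | step 16 | (1S,4R,5S,6S,7R,10R,11R)-7-[(tert-butyldimethylsilyl)oxy]-1-[(triethylsilyl)oxy]longipin-3(12)-en-15-yl acetate | CC(=O)OC[C@]1(C)[C@@H]2[C@H]3[C@@H](O[Si](CC)(CC)CC)CC(=C)[C@@H]2[C@@]3(C)CC[C@H]1O[Si](C)(C)C(C)(C)C
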